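## The problem

The target 27 is an isoflavan quinone. Its benzo ring (ring A, C4a to C8a) is fused to a pyran (ring C: O1, C2, C3, C4), and C3 carries a 2,3-dimethoxy-1,4-benzoquinone (ring B, C1' to C6'). C3 is the only stereocentre and must be S. No other stereocentre can relay its configuration, so it has to come from a reagent or an auxiliary and then survive the whole route. Ring A bears four contiguous oxygens (O1 on C8a, the free hydroxyl on C8, methoxy groups on C7 and C6). Ring B in its reduced form bears the same pattern, so an oxidant cannot be expected to tell the two rings apart unless they are protected differently. The quinone does not tolerate bases, nucleophiles, hydrides or organometallics, and the C3–H next to it is vinylogously acidic. The C8 phenol and the hydroquinone are sensitive to oxidants, so both are best unveiled last under neutral conditions. The single free hydroxyl sits on C8, between O1 and the C7 methoxy group, and needs a method that addresses exactly this carbon. A short construction is possible because of the way ring A is fused: C4a and C8a are shared with the pyran, C8a carries O1, and C6 and C7 carry identical substituents. C8a≡C8 can therefore be an ethynyl ether, C4a≡C5 a propargylic alkyne on the same C2–C3–C4 chain, and C6≡C7 a symmetrical external alkyne.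

## Retrosynthesis

**From 27 to 25.** No skeletal bond is cut. The two quinone oxygens are traced through hydroquinone 26 to the two O–benzyl bonds of 25. The neighbouring choice, methyl ethers removed by oxidative demethylation, is rejected because ring A of such a precursor has the same substitution pattern as ring B and would be oxidised with it. Benzyl ethers leave under neutral hydrogenolysis, and a hydroquinone is oxidised far more readily than the lone ring A phenol. 25 has no quinone and tolerates the organometallic chemistry that comes before it.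

**From 25 to 22.** The C8–O bond is cut. In 22, C8–H is the only aromatic hydrogen flanked by two ether oxygens (O1 and the C7 methoxy). C5–H and C6'–H each have one oxygen neighbour, so ortho-lithiation should select C8. Carrying the C8 oxygen through ring formation instead would need an acetylene diether, or a third boron that could not be told from the other two at the methylation stage. The forward step must avoid metalation of the benzylic CH2 groups of the benzyl ethers.

**From 22 to 20 (through 21).** C6–O and C7–O are replaced by C–B bonds. The two methoxy groups are vicinal and identical, which is what a symmetrical diborylalkyne delivers. Oxidation of an arylboronate at the same carbon and O-methylation are routine. The only demand is that the air-sensitive catechol 21 be methylated without delay.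

**From 20 to 18 and 19.** Three bonds of ring A are cut at once: C4a–C8a, C5–C6 and C7–C8. The classical neighbouring cuts (O1–C2 or C4–C4a) only close the pyran and need ring A as a prefabricated, fully oxygenated arene. This cut builds ring A and the pyran together. The precursor 18 is acyclic apart from ring B and has the one stereocentre already in place; 19 is a stock alkyne. The forward reaction must run at or below room temperature, because the ethynyl ether of 18 can lose ketene through the benzylic C3–H, and it must favour cross- over self-trimerisation.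

**From 18 to 15 and 16 (through 17).** The O1–C8a bond, an O–C(sp) bond, is cut. The oxygen stays with the alcohol 15 and both alkyne carbons come from trichloroethylene 16. The reverse polarity (an ynolate alkylated on oxygen) is not available, since ynolates react at carbon. The forward sequence must also cope with the terminal alkyne already present in 15.

**From 15 to 14, then to 12 and 13.** The C3–C4 bond is cut next to a carboxyl-derived C2, which makes C3 an enolate carbon and lets an oxazolidinone auxiliary set its configuration. The alternative Ar–C3 cut (asymmetric conjugate arylation of a butenolide) would need a hindered, electron-rich ortho-alkoxy arylmetal on a poor acceptor and is less dependable. Alkylation of imide 12 with propargyl bromide 13 and reductive removal of the auxiliary give 15. After reduction, no acidifying group remains next to C3.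

**From 12 to 9 and 10, and from 9 through 8 to 5 and 6 (through 7).** The imide N–acyl bond leads to acid 9 and auxiliary 10. The C1'–CH2 bond of the arylacetic unit is cut to aryl bromide 5 and the zinc enolate 7 of ethyl bromoacetate 6. This two-step entry is shorter than formylation followed by one-carbon homologation.

**From 5 through 4 and 2 (3 in between) to 1.** C–Br, two O–benzyl bonds and the C4–O bond of the phenol are cut. 4 is C2-symmetric, so its two free positions are equivalent and bromination has no regiochemical choice. The para-oxidation of 1 supplies the fourth oxygen of ring B.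

## Roads not taken

**Alternative 1:** Ring B is cut into the alkyne of (3S)-8-(benzyloxy)-3-ethynyl-6,7-dimethoxychroman A2 and the four carbons of dimethyl squarate A3.
- **Forward key step.** The lithium acetylide of A2 adds to A3 to give the 4-alkynyl-4-hydroxycyclobutenone A4. Heating opens the four-membered ring to a ketene, whose carbonyl carbon bonds to the alkyne carbon bearing C3. Transfer of the hydroxyl hydrogen completes the 8-O-benzyl quinone A1 (Moore rearrangement); debenzylation then gives 27.
- **Merits.** Ring B is born in its final oxidation state. Both methoxy groups come with A3, the regiochemistry is built in, and no hydroquinone protection or late oxidation is needed. After its key step this road is one step from the target, against four for the chosen plan, and in that respect it is better.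
- **Weak points.** A2 is itself an enantioenriched chroman with the complete four-oxygen ring A and a propargylic stereocentre, so the hard part of the target is only moved into a separate fragment synthesis. The rearrangement needs boiling aromatic solvent. The diradical can also close to a five-membered alkylidenecyclopentenedione, and the aryl radical next to C3 can abstract hydrogen from C2 or C4. Removing a benzyl group beside a quinone needs reduction and re-oxidation.
- **Comparison.** The chosen plan sets against the shorter end game that ring A and the pyran arise in one operation from an acyclic precursor, and that C3 is fixed by an auxiliary alkylation before any ring exists.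

**Alternative 2:** The C3–C4 and O1–C2 bonds are cut, giving [2,5-bis(benzyloxy)-3,4-dimethoxyphenyl]acetaldehyde A6 and 2-(benzyloxy)-3,4-dimethoxy-6-[(phenylsulfonyl)methyl]phenol A7.
- **Forward key step.** Base releases the ortho-quinone methide A8 from A7. The enamine of A6 with a chiral secondary amine attacks its methylene carbon, and the phenol oxygen closes onto the aldehyde to give lactol A5. Ionic deoxygenation of the lactol, hydrogenolysis and oxidation would finish the synthesis.
- **Merits.** Both aromatic rings are brought in with all oxygens in place. The union is convergent, the stereocentre is made catalytically, and no late C–H oxygenation is needed. In longest linear sequence this road would be clearly shorter than the chosen plan.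
- **Weak points.** The new stereocentre in A5 is both benzylic to ring B and α to a masked aldehyde, in the presence of the amine and base that generate A8. Erosion of configuration through enol or enamine is the expected failure. A6 is an electron-rich arylacetaldehyde prone to self-condensation, and its conjugated enamine is a weak nucleophile towards the donor-stabilised A8.
- **Comparison.** The chosen plan sets configurational security against the lower step count: C3 is made under kinetic control next to an imide and is no longer acidified once the auxiliary is reduced off.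

**Alternative 3:** The C4–C4a bond is cut. The precursor is the aryl ether A10, 3-(benzyloxy)-1-bromo-4,5-dimethoxy-2-{[(2S)-2-[2,5-bis(benzyloxy)-3,4-dimethoxyphenyl]-3-(phenylsulfonyl)propyl]oxy}benzene.
- **Forward key step.** A hindered lithium amide deprotonates the sulfone α-carbon and H5 next to bromine. Loss of bromide gives a benzyne across C4a–C5, and the tethered carbanion adds to C4a to give sulfone A9. Reductive desulfonylation, hydrogenolysis and oxidation follow.
- **Merits.** Ring A is again bought with its oxygens. The stereocentre is set beforehand and is not next to the carbanion. The closure needs no transition metal, and the late lithiation of the chosen plan is avoided; in these respects this road is at least as good.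
- **Weak points.** Only one bond is formed in the key step. The sulfone must be put in and taken out, a pentasubstituted bromophenol has to be prepared and etherified, and two equivalents of a strong amide base act on a substrate with three benzyl ethers.
- **Comparison.** Step counts should be similar. The chosen plan offers three C–C bonds and two rings in one step with no activating group to remove, at the price of a fragile ynol ether and four steps of oxygen adjustment afterwards.

Key step: step 10

## Route

Remark: 19 and the catalyst CpCo(C2H4)2 are treated as stock reagents; the catalyst is prepared from Cp2Co, potassium and ethene and is not counted as a step.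

Step 1
Reactants: 1 2,3-dimethoxyphenol
Product: 2 2,3-dimethoxy-1,4-benzoquinone
Conditions: (KSO3)2NO (2.2 equiv), KH2PO4 buffer, H2O/acetone, 0 °C → rt
Reagents that add atoms: potassium nitrosodisulfonate, [K+].[K+].[O]N(S(=O)(=O)[O-])S(=O)(=O)[O-]
Why: Teuber oxidation of a phenol with a free para position; the nitroxyl radical oxidises C4 and should give the para-quinone.

Step 2
Reactants: 2 2,3-dimethoxy-1,4-benzoquinone
Product: 4 1,4-bis(benzyloxy)-2,3-dimethoxybenzene, via 2,3-dimethoxyhydroquinone 3 (not isolated)
Conditions: Na2S2O4, n-Bu4NBr (cat.), THF/H2O, rt; then KOH (aq), BnBr (excess), rt → 40 °C, argon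
Reagents that add atoms: benzyl bromide, BrCc1ccccc1
Why: Reductive O-alkylation of a quinone: dithionite reduces 2 to the hydroquinone, which is benzylated in the same flask under phase-transfer Williamson conditions before air can re-oxidise it.

Step 3
Reactants: 4 1,4-bis(benzyloxy)-2,3-dimethoxybenzene
Product: 5 1,4-bis(benzyloxy)-5-bromo-2,3-dimethoxybenzene
Conditions: NBS (1.0 equiv), MeCN, 0 °C → rt, dark
Reagents that add atoms: N-bromosuccinimide, O=C1CCC(=O)N1Br
Why: Electrophilic aromatic bromination of a tetraalkoxybenzene; the two free positions of 4 are equivalent by symmetry and the first bromine deactivates the ring against a second one.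

Step 4
Reactants: 5 1,4-bis(benzyloxy)-5-bromo-2,3-dimethoxybenzene; 6 ethyl bromoacetate
Product: 8 ethyl [2,5-bis(benzyloxy)-3,4-dimethoxyphenyl]acetate, via ethyl (bromozincio)acetate 7 (not isolated)
Conditions: Zn, Me3SiCl (cat.), THF, 40 °C; then 5, Pd2(dba)3 (2.5 mol%), XPhos (10 mol%), THF, 65 °C
Reagents that add atoms: none
Why: Negishi coupling of a Reformatsky reagent with an aryl bromide; a bulky electron-rich phosphine on zerovalent palladium is needed for oxidative addition into the electron-rich, ortho-substituted bromide, and the zinc enolate does not self-condense.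

Step 5
Reactants: 8 ethyl [2,5-bis(benzyloxy)-3,4-dimethoxyphenyl]acetate
Product: 9 [2,5-bis(benzyloxy)-3,4-dimethoxyphenyl]acetic acid
Conditions: LiOH·H2O, THF/MeOH/H2O, rt; then HCl (aq) to pH 2
Reagents that add atoms: lithium hydroxide, [Li+].[OH-]
Why: Ester saponification; aryl benzyl and methyl ethers are inert to hydroxide.

Step 6
Reactants: 9 [2,5-bis(benzyloxy)-3,4-dimethoxyphenyl]acetic acid; 10 (4S)-4-benzyl-1,3-oxazolidin-2-one
Product: 12 (4S)-4-benzyl-3-{[2,5-bis(benzyloxy)-3,4-dimethoxyphenyl]acetyl}-1,3-oxazolidin-2-one, via pivalic mixed anhydride 11 (not isolated)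
Conditions: t-BuCOCl, Et3N, THF, −20 °C; then 10, LiCl, −20 °C → rt
Reagents that add atoms: none
Why: N-acylation of the oxazolidinone through the mixed pivalic anhydride; the hindered pivaloyl carbonyl directs attack to the arylacetyl carbonyl, and LiCl/Et3N activates the auxiliary without a strong base.

Step 7
Reactants: 12 (4S)-4-benzyl-3-{[2,5-bis(benzyloxy)-3,4-dimethoxyphenyl]acetyl}-1,3-oxazolidin-2-one; 13 propargyl bromide
Product: 14 (4S)-4-benzyl-3-{(2S)-2-[2,5-bis(benzyloxy)-3,4-dimethoxyphenyl]pent-4-ynoyl}-1,3-oxazolidin-2-one
Conditions: NaN(SiMe3)2, THF, −78 °C; then 13, −78 → −40 °C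
Reagents that add atoms: none
Why: Evans alkylation: the chelated sodium Z-enolate is attacked by propargyl bromide on the face opposite the benzyl group of the auxiliary, which sets the future C3 as S; allylic strain in the product imide guards it against re-enolisation.

Step 8
Reactants: 14 (4S)-4-benzyl-3-{(2S)-2-[2,5-bis(benzyloxy)-3,4-dimethoxyphenyl]pent-4-ynoyl}-1,3-oxazolidin-2-one
Product: 15 (2S)-2-[2,5-bis(benzyloxy)-3,4-dimethoxyphenyl]pent-4-yn-1-ol
Conditions: LiBH4, MeOH (1 equiv), Et2O, 0 °C
Reagents that add atoms: none
Why: Reductive cleavage of the auxiliary: LiBH4 reduces the exocyclic imide carbonyl to the primary alcohol under non-basic conditions, so the α-aryl stereocentre should not epimerise, and 10 is recovered.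

Step 9
Reactants: 15 (2S)-2-[2,5-bis(benzyloxy)-3,4-dimethoxyphenyl]pent-4-yn-1-ol; 16 trichloroethylene
Product: 18 1,4-bis(benzyloxy)-5-[(2S)-1-(ethynyloxy)pent-4-yn-2-yl]-2,3-dimethoxybenzene, via dichlorovinyl ether 17 (not isolated)
Conditions: KH (1.2 equiv), THF, 0 °C; 16, −50 °C → rt; then n-BuLi (3.5 equiv), −78 → −40 °C; MeOH, −78 °C; filtration through Et3N-deactivated silica, kept cold
Reagents that add atoms: none
Why: Established ynol ether synthesis from an alcohol and trichloroethylene: the potassium alkoxide adds to dichloroacetylene formed in situ to give the (E)-1,2-dichlorovinyl ether, n-BuLi eliminates HCl and exchanges the remaining chlorine, and protonation gives the ethynyl ether. The extra equivalent of n-BuLi covers the propargylic alkyne C–H, which is restored by the same methanol quench.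

Step 10
Reactants: 18 1,4-bis(benzyloxy)-5-[(2S)-1-(ethynyloxy)pent-4-yn-2-yl]-2,3-dimethoxybenzene; 19 bis(pinacolatoboryl)ethyne
Product: 20 (3S)-3-[2,5-bis(benzyloxy)-3,4-dimethoxyphenyl]-6,7-bis(4,4,5,5-tetramethyl-1,3,2-dioxaborolan-2-yl)chroman
Conditions: CpCo(C2H4)2 (20 mol%), 19 (3 equiv), THF, −20 → 20 °C, slow addition of 18, argon sweep
Reagents that add atoms: none
Why: This is a metal-catalysed [2+2+2] cyclotrimerisation of an α,ω-diyne with a monoalkyne, the closest known reaction type being CpCo-catalysed cocyclisation with alkoxyalkynes, heteroatom-tethered diynes and alkynylboronates. Loss of ethene frees monovalent cobalt, which binds both alkyne units of 18 and couples them oxidatively to a cobaltacyclopentadiene; this forms C4a–C8a and closes the pyran as the six-membered ring annulated to the metallacycle, the O1–C2–C3–C4 tether making the coupling intramolecular. Insertion of 19 into a Co–C bond (or its formal [4+2] addition to the metallacycle) and reductive elimination form C5–C6 and C7–C8 and close ring A as the benzene ring, which is then displaced from cobalt by fresh alkyne. No stereocentre is formed, and C3 is untouched because no acidic or metal-bound position adjoins it. The selectivity needed is cross- over self-trimerisation of 18: 19 is too hindered to trimerise itself, is used in excess, and 18 is added slowly so that its stationary concentration stays low. Regiochemistry is not in question, since 19 is symmetrical and the tether fixes the orientation of the diyne, placing the ynol ether oxygen as O1 and the borons on C6 and C7. CpCo(C2H4)2 is chosen over CpCo(CO)2 because it turns over at or below room temperature without irradiation or boiling solvent, which the ethynyl ether of 18 (retro-ene loss of ketene through the benzylic C3–H) would not survive.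

Step 11
Reactants: 20 (3S)-3-[2,5-bis(benzyloxy)-3,4-dimethoxyphenyl]-6,7-bis(4,4,5,5-tetramethyl-1,3,2-dioxaborolan-2-yl)chroman
Product: 21 (3S)-3-[2,5-bis(benzyloxy)-3,4-dimethoxyphenyl]chroman-6,7-diol
Conditions: NaBO3·4H2O, THF/H2O, rt, argon; NH4Cl (aq) work-up, crude used at once
Reagents that add atoms: sodium perborate tetrahydrate, [Na+].[Na+].O[B-]1(O)OO[B-](O)(O)OO1
Why: Perborate ipso-hydroxylation of arylboronic esters: each aryl group migrates from boron to oxygen at the same carbon, so the catechol oxygens appear exactly on C6 and C7; ethers are inert and air is excluded because 21 is easily oxidised.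

Step 12
Reactants: 21 (3S)-3-[2,5-bis(benzyloxy)-3,4-dimethoxyphenyl]chroman-6,7-diol
Product: 22 (3S)-3-[2,5-bis(benzyloxy)-3,4-dimethoxyphenyl]-6,7-dimethoxychroman
Conditions: MeI, K2CO3, DMF, rt, argon
Reagents that add atoms: iodomethane, CI
Why: Williamson O-methylation of both phenolic hydroxyls; no other acidic group is present.

Step 13
Reactants: 22 (3S)-3-[2,5-bis(benzyloxy)-3,4-dimethoxyphenyl]-6,7-dimethoxychroman
Product: 25 (3S)-3-[2,5-bis(benzyloxy)-3,4-dimethoxyphenyl]-6,7-dimethoxychroman-8-ol, via 8-lithiochroman 23 (not isolated), via dimethyl 8-chromanylboronate 24 (not isolated)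
Conditions: n-BuLi (1.3 equiv), THF, 0 °C; B(OMe)3, −78 °C → rt; then AcOH, H2O2 (30%), 0 °C → rt
Reagents that add atoms: hydrogen peroxide, OO
Why: Directed ortho-metalation followed by borylation and oxidation: C8–H is the only ring hydrogen flanked by two coordinating oxygens (O1 and the C7 methoxy), so n-BuLi should remove it in preference to C5–H, C6'–H and the benzylic CH2 groups; the aryllithium is trapped as the boronate and oxidised to the phenol under acidic peroxide.

Step 14
Reactants: 25 (3S)-3-[2,5-bis(benzyloxy)-3,4-dimethoxyphenyl]-6,7-dimethoxychroman-8-ol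
Product: 27 5-[(3S)-8-hydroxy-6,7-dimethoxychroman-3-yl]-2,3-dimethoxy-1,4-benzoquinone, via hydroquinone 26 (not isolated)
Conditions: H2 (1 atm), Pd/C (10%), EtOAc, rt; filtered under argon; then Ag2O (1.5 equiv), Na2SO4, rt
Reagents that add atoms: none
Why: Catalytic hydrogenolysis cleaves both aryl benzyl ethers and leaves the methyl ethers and the chroman intact; Ag2O then dehydrogenates the 2,3-dimethoxyhydroquinone, which is oxidised far more easily than the ring A phenol. Both stages are neutral, so C3 next to the new quinone is not at risk.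

## Compound list

1 | 2,3-dimethoxyphenol | COc1cccc(O)c1OC | starting material
2 | 2,3-dimethoxy-1,4-benzoquinone | COC1=C(OC)C(=O)C=CC1=O | intermediate
3 | 2,3-dimethoxybenzene-1,4-diol | COc1c(O)ccc(O)c1OC | intermediate
4 | 1,4-bis(benzyloxy)-2,3-dimethoxybenzene | COc1c(OC)c(OCc2ccccc2)ccc1OCc1ccccc1 | intermediate
5 | 1,4-bis(benzyloxy)-5-bromo-2,3-dimethoxybenzene | COc1c(OC)c(OCc2ccccc2)cc(Br)c1OCc1ccccc1 | intermediate
6 | ethyl bromoacetate | CCOC(=O)CBr | starting material
7 | ethyl (bromozincio)acetate | CCOC(=O)C[Zn]Br | intermediate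
8 | ethyl [2,5-bis(benzyloxy)-3,4-dimethoxyphenyl]acetate | COc1c(OC)c(OCc2ccccc2)cc(CC(=O)OCC)c1OCc1ccccc1 | intermediate
9 | [2,5-bis(benzyloxy)-3,4-dimethoxyphenyl]acetic acid | COc1c(OC)c(OCc2ccccc2)cc(CC(=O)O)c1OCc1ccccc1 | intermediate
10 | (4S)-4-benzyl-1,3-oxazolidin-2-one | O=C1OC[C@H](Cc2ccccc2)N1 | starting material
11 | [2,5-bis(benzyloxy)-3,4-dimethoxyphenyl]acetic pivalic anhydride | COc1c(OC)c(OCc2ccccc2)cc(CC(=O)OC(=O)C(C)(C)C)c1OCc1ccccc1 | intermediate
12 | (4S)-4-benzyl-3-{[2,5-bis(benzyloxy)-3,4-dimethoxyphenyl]acetyl}-1,3-oxazolidin-2-one | COc1c(OC)c(OCc2ccccc2)cc(CC(=O)N2[C@@H](Cc3ccccc3)COC2=O)c1OCc1ccccc1 | intermediate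
13 | propargyl bromide (3-bromoprop-1-yne) | BrCC#C | starting material
14 | (4S)-4-benzyl-3-{(2S)-2-[2,5-bis(benzyloxy)-3,4-dimethoxyphenyl]pent-4-ynoyl}-1,3-oxazolidin-2-one | COc1c(OC)c(OCc2ccccc2)cc([C@H](CC#C)C(=O)N2[C@@H](Cc3ccccc3)COC2=O)c1OCc1ccccc1 | intermediate
15 | (2S)-2-[2,5-bis(benzyloxy)-3,4-dimethoxyphenyl]pent-4-yn-1-ol | COc1c(OC)c(OCc2ccccc2)cc([C@H](CC#C)CO)c1OCc1ccccc1 | intermediate
16 | trichloroethylene | ClC=C(Cl)Cl | starting material
17 | 1,4-bis(benzyloxy)-5-[(2S)-1-{[(E)-1,2-dichloroethenyl]oxy}pent-4-yn-2-yl]-2,3-dimethoxybenzene | COc1c(OC)c(OCc2ccccc2)cc([C@H](CC#C)CO/C(Cl)=C\Cl)c1OCc1ccccc1 | intermediate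
18 | 1,4-bis(benzyloxy)-5-[(2S)-1-(ethynyloxy)pent-4-yn-2-yl]-2,3-dimethoxybenzene | COc1c(OC)c(OCc2ccccc2)cc([C@H](CC#C)COC#C)c1OCc1ccccc1 | intermediate
19 | bis(pinacolatoboryl)ethyne [1,2-bis(4,4,5,5-tetramethyl-1,3,2-dioxaborolan-2-yl)ethyne] | CC1(C)OB(OC1(C)C)C#CB1OC(C)(C)C(C)(C)O1 | starting material
20 | (3S)-3-[2,5-bis(benzyloxy)-3,4-dimethoxyphenyl]-6,7-bis(4,4,5,5-tetramethyl-1,3,2-dioxaborolan-2-yl)chroman | COc1c(OC)c(OCc2ccccc2)cc([C@H]2COc3cc(B4OC(C)(C)C(C)(C)O4)c(B4OC(C)(C)C(C)(C)O4)cc3C2)c1OCc1ccccc1 | intermediate
21 | (3S)-3-[2,5-bis(benzyloxy)-3,4-dimethoxyphenyl]chroman-6,7-diol | COc1c(OC)c(OCc2ccccc2)cc([C@H]2COc3cc(O)c(O)cc3C2)c1OCc1ccccc1 | intermediate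
22 | (3S)-3-[2,5-bis(benzyloxy)-3,4-dimethoxyphenyl]-6,7-dimethoxychroman | COc1c(OC)c(OCc2ccccc2)cc([C@H]2COc3cc(OC)c(OC)cc3C2)c1OCc1ccccc1 | intermediate
23 | [(3S)-3-[2,5-bis(benzyloxy)-3,4-dimethoxyphenyl]-6,7-dimethoxychroman-8-yl]lithium | COc1c(OC)c(OCc2ccccc2)cc([C@H]2COc3c(cc(OC)c(OC)c3[Li])C2)c1OCc1ccccc1 | intermediate
24 | dimethyl [(3S)-3-[2,5-bis(benzyloxy)-3,4-dimethoxyphenyl]-6,7-dimethoxychroman-8-yl]boronate | COc1c(OC)c(OCc2ccccc2)cc([C@H]2COc3c(cc(OC)c(OC)c3B(OC)OC)C2)c1OCc1ccccc1 | intermediate
25 | (3S)-3-[2,5-bis(benzyloxy)-3,4-dimethoxyphenyl]-6,7-dimethoxychroman-8-ol | COc1c(OC)c(OCc2ccccc2)cc([C@H]2COc3c(cc(OC)c(OC)c3O)C2)c1OCc1ccccc1 | intermediate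
26 | 5-[(3S)-8-hydroxy-6,7-dimethoxychroman-3-yl]-2,3-dimethoxybenzene-1,4-diol | COc1c(OC)c(O)cc([C@H]2COc3c(cc(OC)c(OC)c3O)C2)c1O | intermediate
27 | 5-[(3S)-8-hydroxy-6,7-dimethoxychroman-3-yl]-2,3-dimethoxy-1,4-benzoquinone | COC1=C(OC)C(=O)C([C@H]2COc3c(cc(OC)c(OC)c3O)C2)=CC1=O | target

## Step count and risks

Total step count: 14. Longest linear sequence: 14 steps (1 to 27); 6, 10, 13, 16 and 19 are purchased and enter directly.

**Step 10 (key step).** Most likely to go wrong: self-trimerisation and oligomerisation of 18 through its two unhindered terminal alkynes outrunning the insertion of the hindered alkyne 19. The ethynyl ether may also decay (retro-ene loss of ketene, hydration on work-up) before the catalyst turns over, and the metal may be trapped as a cyclobutadiene or ethene-derived cyclohexadiene complex. The fallback buys ring A and closes the pyran at O1–C2.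
- Commercial 2-hydroxy-4,5-dimethoxybenzaldehyde would be protected to 4,5-dimethoxy-2-(methoxymethoxy)benzaldehyde F1 (MOMCl, i-Pr2NEt), reduced to [4,5-dimethoxy-2-(methoxymethoxy)phenyl]methanol F2 (NaBH4) and brominated to 1-(bromomethyl)-4,5-dimethoxy-2-(methoxymethoxy)benzene F3 (PBr3, used at once).
- The sodium enolate of 12 would be alkylated with F3 in place of 13, under the same facial control, to give (4S)-4-benzyl-3-{(2S)-2-[2,5-bis(benzyloxy)-3,4-dimethoxyphenyl]-3-[4,5-dimethoxy-2-(methoxymethoxy)phenyl]propanoyl}-1,3-oxazolidin-2-one F4.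
- LiBH4 would give (2S)-2-[2,5-bis(benzyloxy)-3,4-dimethoxyphenyl]-3-[4,5-dimethoxy-2-(methoxymethoxy)phenyl]propan-1-ol F5, and HCl in MeOH would free 2-{(2S)-2-[2,5-bis(benzyloxy)-3,4-dimethoxyphenyl]-3-hydroxypropyl}-4,5-dimethoxyphenol F6.
- A Mitsunobu closure (PPh3, DIAD) would form O1–C2 and give 22, where the route is rejoined before step 13.

**Step 9.** Most likely to go wrong: KH also deprotonating the terminal alkyne, so that the acetylide adds to dichloroacetylene, or the alkoxide cyclising onto the alkyne. The product may also be lost by hydration or thermal fragmentation during isolation. The fallback avoids a free alkoxide. 15 would be formylated (formic acetic anhydride, pyridine) to (2S)-2-[2,5-bis(benzyloxy)-3,4-dimethoxyphenyl]pent-4-yn-1-yl formate F7. Ramirez dibromo-olefination of the formate carbonyl (CBr4, PPh3) would give 1,4-bis(benzyloxy)-5-{(2S)-1-[(2,2-dibromoethenyl)oxy]pent-4-yn-2-yl}-2,3-dimethoxybenzene F8. n-BuLi (3.3 equiv, −78 °C) with a methanol quench would then eliminate and exchange to give 18, where the route is rejoined.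

**Step 13.** Most likely to go wrong: competing deprotonation of the benzylic CH2 groups of the two benzyl ethers, followed by [1,2]-Wittig rearrangement, or partial lithiation at C5 or C6'. The fallback changes the protecting groups before the lithiation.
- 22 would be hydrogenolysed (H2, Pd/C) to 5-[(3S)-6,7-dimethoxychroman-3-yl]-2,3-dimethoxybenzene-1,4-diol F9.
- Silylation (i-Pr3SiOTf, 2,6-lutidine) would give (3S)-3-{3,4-dimethoxy-2,5-bis[(triisopropylsilyl)oxy]phenyl}-6,7-dimethoxychroman F10. Its bulky silyl ethers have no acidic CH2 and shield C6'.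
- The lithiation, borylation and oxidation of step 13 would then give (3S)-3-{3,4-dimethoxy-2,5-bis[(triisopropylsilyl)oxy]phenyl}-6,7-dimethoxychroman-8-ol F11.
- Fluoride (n-Bu4NF buffered with AcOH) would release hydroquinone 26, where the route is rejoined for the Ag2O oxidation of step 14.

**Step 11.** Most likely to go wrong: air oxidation of the electron-rich catechol (or its anion) to the ortho-quinone and decomposition during the basic oxidative work-up. The fallback never handles the free catechol. After the perborate oxidation of 20, the mixture would be reduced with Na2S2O3 and acetylated in the same flask (Ac2O, pyridine) to the stable (3S)-3-[2,5-bis(benzyloxy)-3,4-dimethoxyphenyl]chroman-6,7-diyl diacetate F12. K2CO3 and MeI in MeOH/DMF under argon would then cleave the acetates and methylate the phenoxides as they form, giving 22, where the route is rejoined.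

**Step 4.** Most likely to go wrong: slow oxidative addition into the electron-rich bromide flanked by a benzyloxy group, so that protonation or homocoupling of the zinc enolate wins. The fallback makes the aryl–CH2 bond with an aryllithium. Bromine–lithium exchange on 5 (n-BuLi, −78 °C) and opening of oxirane (BF3·OEt2) would give 2-[2,5-bis(benzyloxy)-3,4-dimethoxyphenyl]ethan-1-ol F13. Oxidation of the primary alcohol (TEMPO, PhI(OAc)2, MeCN/H2O) would give acid 9, where the route is rejoined at step 6.

## Further compounds

F1 | step 10 | 4,5-dimethoxy-2-(methoxymethoxy)benzaldehyde | COCOc1cc(OC)c(OC)cc1C=O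
F2 | step 10 | [4,5-dimethoxy-2-(methoxymethoxy)phenyl]methanol | COCOc1cc(OC)c(OC)cc1CO
F3 | step 10 | 1-(bromomethyl)-4,5-dimethoxy-2-(methoxymethoxy)benzene | COCOc1cc(OC)c(OC)cc1CBr
F4 | step 10 | (4S)-4-benzyl-3-{(2S)-2-[2,5-bis(benzyloxy)-3,4-dimethoxyphenyl]-3-[4,5-dimethoxy-2-(methoxymethoxy)phenyl]propanoyl}-1,3-oxazolidin-2-one | COc1c(OC)c(OCc2ccccc2)cc([C@H](Cc2cc(OC)c(OC)cc2OCOC)C(=O)N2[C@@H](Cc3ccccc3)COC2=O)c1OCc1ccccc1
F5 | step 10 | (2S)-2-[2,5-bis(benzyloxy)-3,4-dimethoxyphenyl]-3-[4,5-dimethoxy-2-(methoxymethoxy)phenyl]propan-1-ol | COc1c(OC)c(OCc2ccccc2)cc([C@H](Cc2cc(OC)c(OC)cc2OCOC)CO)c1OCc1ccccc1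
F6 | step 10 | 2-{(2S)-2-[2,5-bis(benzyloxy)-3,4-dimethoxyphenyl]-3-hydroxypropyl}-4,5-dimethoxyphenol | COc1c(OC)c(OCc2ccccc2)cc([C@H](Cc2cc(OC)c(OC)cc2O)CO)c1OCc1ccccc1
F7 | step 9 | (2S)-2-[2,5-bis(benzyloxy)-3,4-dimethoxyphenyl]pent-4-yn-1-yl formate | COc1c(OC)c(OCc2ccccc2)cc([C@H](CC#C)COC=O)c1OCc1ccccc1
F8 | step 9 | 1,4-bis(benzyloxy)-5-{(2S)-1-[(2,2-dibromoethenyl)oxy]pent-4-yn-2-yl}-2,3-dimethoxybenzene | COc1c(OC)c(OCc2ccccc2)cc([C@H](CC#C)COC=C(Br)Br)c1OCc1ccccc1
F9 | step 13 | 5-[(3S)-6,7-dimethoxychroman-3-yl]-2,3-dimethoxybenzene-1,4-diol | COc1c(OC)c(O)cc([C@H]2COc3cc(OC)c(OC)cc3C2)c1O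
F10 | step 13 | (3S)-3-{3,4-dimethoxy-2,5-bis[(triisopropylsilyl)oxy]phenyl}-6,7-dimethoxychroman | COc1c(OC)c(O[Si](C(C)C)(C(C)C)C(C)C)cc([C@H]2COc3cc(OC)c(OC)cc3C2)c1O[Si](C(C)C)(C(C)C)C(C)C
F11 | step 13 | (3S)-3-{3,4-dimethoxy-2,5-bis[(triisopropylsilyl)oxy]phenyl}-6,7-dimethoxychroman-8-ol | COc1c(OC)c(O[Si](C(C)C)(C(C)C)C(C)C)cc([C@H]2COc3c(cc(OC)c(OC)c3O)C2)c1O[Si](C(C)C)(C(C)C)C(C)C
F12 | step 11 | (3S)-3-[2,5-bis(benzyloxy)-3,4-dimethoxyphenyl]chroman-6,7-diyl diacetate | COc1c(OC)c(OCc2ccccc2)cc([C@H]2COc3cc(OC(C)=O)c(OC(C)=O)cc3C2)c1OCc1ccccc1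
F13 | step 4 | 2-[2,5-bis(benzyloxy)-3,4-dimethoxyphenyl]ethan-1-ol | COc1c(OC)c(OCc2ccccc2)cc(CCO)c1OCc1ccccc1
A1 | alternative 1 | 5-[(3S)-8-(benzyloxy)-6,7-dimethoxychroman-3-yl]-2,3-dimethoxy-1,4-benzoquinone | COC1=C(OC)C(=O)C([C@H]2COc3c(cc(OC)c(OC)c3OCc3ccccc3)C2)=CC1=O
A2 | alternative 1 | (3S)-8-(benzyloxy)-3-ethynyl-6,7-dimethoxychroman | C#C[C@H]1COc2c(cc(OC)c(OC)c2OCc2ccccc2)C1
A3 | alternative 1 | dimethyl squarate (3,4-dimethoxycyclobut-3-ene-1,2-dione) | COC1=C(OC)C(=O)C1=O
A4 | alternative 1 | 4-{[(3S)-8-(benzyloxy)-6,7-dimethoxychroman-3-yl]ethynyl}-4-hydroxy-2,3-dimethoxycyclobut-2-en-1-one (carbinol carbon not defined) | COC1=C(OC)C(O)(C#C[C@H]2COc3c(cc(OC)c(OC)c3OCc3ccccc3)C2)C1=O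
A5 | alternative 2 | (3S)-8-(benzyloxy)-3-[2,5-bis(benzyloxy)-3,4-dimethoxyphenyl]-6,7-dimethoxychroman-2-ol (both C2 epimers) | COc1c(OC)c(OCc2ccccc2)cc([C@H]2C(O)Oc3c(cc(OC)c(OC)c3OCc3ccccc3)C2)c1OCc1ccccc1
A6 | alternative 2 | [2,5-bis(benzyloxy)-3,4-dimethoxyphenyl]acetaldehyde | COc1c(OC)c(OCc2ccccc2)cc(CC=O)c1OCc1ccccc1
A7 | alternative 2 | 2-(benzyloxy)-3,4-dimethoxy-6-[(phenylsulfonyl)methyl]phenol | COc1cc(CS(=O)(=O)c2ccccc2)c(O)c(OCc2ccccc2)c1OC
A8 | alternative 2 | 2-(benzyloxy)-3,4-dimethoxy-6-methylidenecyclohexa-2,4-dien-1-one | O=C1C(OCc2ccccc2)=C(OC)C(OC)=CC1=C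
A9 | alternative 3 | (3S)-8-(benzyloxy)-3-[2,5-bis(benzyloxy)-3,4-dimethoxyphenyl]-6,7-dimethoxy-4-(phenylsulfonyl)chroman (both C4 epimers) | COc1c(OC)c(OCc2ccccc2)cc([C@H]2COc3c(cc(OC)c(OC)c3OCc3ccccc3)C2S(=O)(=O)c2ccccc2)c1OCc1ccccc1
A10 | alternative 3 | 3-(benzyloxy)-1-bromo-4,5-dimethoxy-2-{[(2S)-2-[2,5-bis(benzyloxy)-3,4-dimethoxyphenyl]-3-(phenylsulfonyl)propyl]oxy}benzene | COc1c(OC)c(OCc2ccccc2)cc([C@@H](COc2c(Br)cc(OC)c(OC)c2OCc2ccccc2)CS(=O)(=O)c2ccccc2)c1OCc1ccccc1
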